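## Analysis of the target

Target 20 is a hexaphenolic chalcone–flavanone dimer. Its core is a 5,7-dihydroxyflavanone (rings A and C, with the 4-hydroxyphenyl ring B on C2). C3 carries a second aryl group, ring D, a 2-hydroxyphenyl whose C5 bears an (E)-enone ending in a 2,4-dihydroxyphenyl ketone. The only stereocentres are C2 (R) and C3 (S), adjacent in ring C and trans, so both aryl groups can sit equatorial; this is the thermodynamically preferred arrangement. C3–H is benzylic and α to the C4 ketone and therefore epimerisable, which is harmless as long as C2 holds. C2–O1 is a benzylic aryl ether para to the ring B oxygen and β to the ketone, so ionisation, or enolisation followed by β-elimination to an achiral α-aryl chalcone, would erase the absolute configuration. The 2'-hydroxychalcone rules out hydrogenolysis and cyclises under base or acid, and ring A is a carbon nucleophile, so the late steps must be neutral or Lewis acidic and six phenols must be handled with two kinds of protecting group. The difficulty is therefore to set C2 absolutely and then never expose it to soluble base. The strategy rests on C2–C3–C4 being a three-carbon carboxylic acid unit joined to ring A through O1 (on C8a) and through C4 (on C4a), two adjacent positions of a symmetric phloroglucinol ring. Ring C is thus a 2,3-diaryl β-lactone plus a 3,5-dioxygenated phenol.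

## Retrosynthetic reasoning

**20 ⇐ 19 ⇐ 18 (protecting groups).** No skeletal bond is cut. 20 is unmasked from 19 by Lewis acid cleavage of five benzyl ethers, the only general phenol deprotection here that leaves the enone unreduced. 19 comes from 18 by removal of the ring B pivalate under neutral conditions. The pivalate goes first so that the polyphenol appears only in the last operation and no step after ring C formation needs alkoxide.

**18 ⇐ 13 + 17 (ring D C5–vinyl bond).** The enone is too fragile to pass through ketene, phenoxide and anhydride chemistry, so it is attached last by a Heck coupling. The ring D bromide of 13 is inert in every earlier step and sits para to the ring D oxygen, where bromination of a phenol places it. The forward reaction must give the (E)-alkene without a soluble base reaching C3–H.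

**17 ⇐ 15 ⇐ 14.** The vinyl ketone is the acetyl group of 14 plus one carbon (Mannich addition and elimination through 16) after both phenols are benzylated. The 2'-oxygen is capped so that the chalcone cannot close to a flavanone during the coupling.

**13 ⇐ 9 + 10 (O1–C2 and C4–C4a, the key disconnection).** These two bonds join the three-carbon unit to ring A. Cutting both leaves phenol 10, whose two ortho carbons are equivalent, and cis-β-lactone 9, which already holds both stereocentres. The forward step must open 9 at its benzylic carbon with clean inversion (via 11), so that the cis lactone becomes the trans flavanone, and then acylate ring A through mixed anhydride 12. Cutting C2–C3 or C3–C4 instead would mean creating a stereocentre in the ring-forming step itself.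

**9 ⇐ 5 + 7 (lactone C3–C4 and acyl–oxygen bonds).** A catalytic asymmetric ketene–aldehyde cyclocondensation through ketene 8 sets both centres at once and gives the cis isomer that the inversion requires. Aldehyde 7 carries a pivalate so that ring B is not a strong donor.

**5 ⇐ 4 ⇐ 2 ⇐ 1 and 7 ⇐ 6.** These are functional-group operations on two cheap acids and phenols: para-bromination, benzylation (through 3), acid chloride formation, and pivaloylation.

## Alternatives that were turned down

**Alternative 1:** disconnection at C2–C3.
- **Key step.** Deoxybenzoin A1, whose ring A oxygen carries a 4-hydroxybenzyl group, would be oxidised by two electrons (a quinone oxidant or an anode) to the O-aryl para-quinone methide level. The ketone enol, held by a chiral Brønsted acid, would add to the exocyclic carbon to give A2, closing ring C and setting both centres.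
- **For.** A1 comes from classical deoxybenzoin chemistry, ring B arrives with its phenol free, and both stereocentres come from one catalytic event. On economy of the stereochemical part this plan is the stronger one.
- **Against.** The intermediate is at the aldehyde oxidation level, a masked mixed acetal, so water or a phenol can cleave ring A off. The oxidant must pick the hydroxybenzyl ether beside a very electron-rich ring A. Facial control for an oxygen-tethered enol addition would have to be found. Ring D must carry a masked aldehyde through oxidation and acid, with the enone still to build.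
- **Comparison.** The chosen route moves C2 into the molecule by a stereospecific inversion instead of discovering it in an untested asymmetric cyclisation, and no electron-rich ring meets an oxidant.

**Alternative 2:** disconnection at O1–C2 and C3–C4.
- **Key step.** Salicylaldehyde A3, an orthoester and a chiral Brønsted acid would give a 4-methoxy ortho-quinone methide that adds across (E)-stilbene A4 to give the 4-methoxyflavan A5.
- **For.** It is the most convergent plan: two achiral pieces, two ring bonds in one cycloaddition, and the trans relationship follows from the alkene geometry. On convergence it beats the chosen route and equals it in bonds formed in the ring-forming event.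
- **Against.** Regiochemistry depends on ring B stabilising the developing cation better than ring D, and both are oxygenated. C4 arrives as a methyl ether and must be hydrolysed and oxidised at a benzylic position flanked by ring A, which ionises readily; this costs two or three steps and a discarded stereocentre.
- **Comparison.** The chosen route delivers C4 as the ketone directly and has no regiochemical question, because the phenoxide oxygen and the ortho carbon of ring A can only join the lactone one way round.

**Alternative 3:** disconnection at C3–C4.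
- **Key step.** In aldehyde A6, fluoride would free the ring D phenoxide, which expels acetate to give an ortho-quinone methide. The carbene-derived acyl anion equivalent of the ring A aldehyde would add to C3 to give A7.
- **For.** The ketone forms at the right oxidation level under mild, non-acidic conditions, the closure is intramolecular, and the ring D phenol emerges free. In directness for C4 it matches the chosen route.
- **Against.** A6 needs C2 set beforehand in an acyclic aryl ether of a 1,2-dioxygenated diarylethane, which is a long preparation. The quinone methide has a hydrogen on the neighbouring C2 and can tautomerise to a vinyl ether, destroying that centre. The aldehyde sits between two ortho oxygens and is hindered. The basic medium then meets a flavanone that opens by β-elimination.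
- **Comparison.** The chosen route reaches precursor 9 in few steps, and C2 stays tetrahedral throughout, changing partners in a single concerted displacement.

Key step: step 6

**Remarks on the chemistry.**
- Phenol 10 is taken as a catalogue compound.
- The quinidine-derived catalyst is written for the (3S,4S) lactone by analogy with the sense this catalyst family shows with alkyl ketenes. If the first batch proved to be the mirror image, the quinine-derived pseudoenantiomer would be used and nothing else would change.

## Route

Step 1
Reactants: 1 (2-hydroxyphenyl)acetic acid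
Product: 2 (5-bromo-2-hydroxyphenyl)acetic acid
Conditions: NBS (1.0 equiv), MeCN, 0 °C
Reagents that add atoms: N-bromosuccinimide, O=C1CCC(=O)N1Br
Why: Electrophilic aromatic bromination; the hydroxyl group directs to its para position (C5), the least hindered activated site, so one equivalent of reagent in the cold should give the 5-bromide with little ortho or dibromo product.

Step 2
Reactants: 2 (5-bromo-2-hydroxyphenyl)acetic acid
Product: 4 [2-(benzyloxy)-5-bromophenyl]acetic acid, via benzyl ester 3 (not isolated)
Conditions: BnBr, K2CO3, DMF, 50 °C; then NaOH, MeOH/H2O, 50 °C; HCl work-up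
Reagents that add atoms: benzyl bromide, BrCc1ccccc1; sodium hydroxide, [Na+].[OH-]
Why: Williamson O-alkylation of the phenoxide (the carboxylate is benzylated as well), then saponification of benzyl ester 3 in the same flask; the aryl benzyl ether is inert to hydroxide.

Step 3
Reactants: 4 [2-(benzyloxy)-5-bromophenyl]acetic acid
Product: 5 [2-(benzyloxy)-5-bromophenyl]acetyl chloride
Conditions: (COCl)2, DMF (cat.), CH2Cl2, 0 °C → rt; used crude
Reagents that add atoms: oxalyl chloride, ClC(=O)C(=O)Cl
Why: DMF-catalysed (Vilsmeier-type) acid chloride formation under cold, non-forcing conditions; the product is used at once so that the ortho benzyloxy oxygen has no time to attack the acyl chloride.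

Step 4
Reactants: 6 4-hydroxybenzaldehyde
Product: 7 4-formylphenyl pivalate
Conditions: PivCl, Et3N, DMAP (cat.), CH2Cl2, 0 °C → rt
Reagents that add atoms: pivaloyl chloride, CC(C)(C)C(=O)Cl
Why: Nucleophile-catalysed O-acylation of the phenol; the pivalate is chosen because its hindered carbonyl resists phenoxide attack later and because it turns the para oxygen from a strong donor into a weak one.

Step 5
Reactants: 5 [2-(benzyloxy)-5-bromophenyl]acetyl chloride; 7 4-formylphenyl pivalate
Product: 9 4-[(2S,3S)-3-[2-(benzyloxy)-5-bromophenyl]-4-oxooxetan-2-yl]phenyl pivalate (cis-β-lactone), via aryl ketene 8 (not isolated)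
Conditions: O-trimethylsilylquinidine (15 mol %), LiClO4, i-Pr2NEt, CH2Cl2/Et2O, −78 °C, slow addition of 5
Reagents that add atoms: none
Why: Lewis base/Lewis acid co-catalysed acyl halide–aldehyde cyclocondensation (formal [2+2] ketene–aldehyde cycloaddition): the amine base forms ketene 8, the quinuclidine nitrogen converts it into a chiral ammonium (Z)-enolate that adds to the LiClO4-activated aldehyde through a closed transition state and lactonises to the cis lactone, the alkaloid shielding one enolate face and so setting C3 and C4 together; slow addition keeps the ketene concentration low and suppresses dimerisation.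

Step 6
Reactants: 9 4-[(2S,3S)-3-[2-(benzyloxy)-5-bromophenyl]-4-oxooxetan-2-yl]phenyl pivalate; 10 3,5-bis(benzyloxy)phenol
Product: 13 4-[(2R,3S)-5,7-bis(benzyloxy)-3-[2-(benzyloxy)-5-bromophenyl]-4-oxochroman-2-yl]phenyl pivalate (2,3-trans), via potassium 3-aryloxypropanoate 11 (not isolated), via mixed trifluoroacetic anhydride 12 (not isolated)
Conditions: 10, KH, 18-crown-6, THF, 0 °C; then 9, 0 °C → rt; then CH2Cl2, (CF3CO)2O, 0 °C
Reagents that add atoms: none
Why: The crown-ether-separated potassium phenoxide of 10 attacks the benzylic C4 of the lactone from the face opposite the ring oxygen (SN2, alkyl–oxygen cleavage driven by release of ring strain), forming O1–C2 with inversion and giving carboxylate 11; trifluoroacetic anhydride then turns 11 into mixed anhydride 12, whose acyl carbon is attacked by the ring A carbon ortho to O1 to form C4–C4a. The closest known reactions are the alkyl–oxygen opening of β-lactones by phenoxides and other soft nucleophiles with inversion, and the anhydride-mediated cyclisation of 3-aryloxypropanoic acids to chroman-4-ones. Ring C closes as a six-membered ring by intramolecular Friedel–Crafts acylation (6-exo-trig with respect to the acyl C=O); the two ortho carbons of ring A are equivalent and the para carbon cannot reach, so no regiochemical question arises. C2 (R) is controlled by the configuration of lactone C4 through stereospecific inversion, and C3 (S) is carried over from the lactone. Should C3 epimerise by enolisation at any stage, the trans isomer with both aryl groups equatorial is the thermodynamic sink, so the absolute configuration of the product depends only on lactone C4. The step needs O- over C-alkylation and alkyl– over acyl–oxygen attack: a free phenoxide in an aprotic medium reacts at oxygen, the strained benzylic carbon is the soft site, and acyl attack is reversible because the resulting alkoxide relactonises. Elimination, which plagues open-chain β-leaving groups next to an acidic α-hydrogen, is shut off because the lactone enolate is orthogonal to the breaking C–O bond, and the pivalate keeps ring B from ionising C4 or promoting loss of CO2. Acylation by the tethered, more electron-rich acyl group should outrun trifluoroacetylation of ring A if the anhydride is kept near stoichiometric and cold.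

Step 7
Reactants: 14 1-(2,4-dihydroxyphenyl)ethanone
Product: 15 1-[2,4-bis(benzyloxy)phenyl]ethanone
Conditions: BnBr (excess), K2CO3, DMF, 70 °C
Reagents that add atoms: benzyl bromide, BrCc1ccccc1
Why: Williamson O-benzylation; the forcing conditions also alkylate the hydrogen-bonded 2'-hydroxyl, which must be capped so that the later chalcone cannot cyclise onto its own enone.

Step 8
Reactants: 15 1-[2,4-bis(benzyloxy)phenyl]ethanone
Product: 17 1-[2,4-bis(benzyloxy)phenyl]prop-2-en-1-one, via Mannich base 16 (not isolated)
Conditions: (CH2O)n, i-Pr2NH·CF3CO2H, CF3CO2H (cat.), THF, reflux; used fresh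
Reagents that add atoms: formaldehyde (as paraformaldehyde), C=O
Why: Mannich reaction followed by β-elimination (α-methylenation of a methyl ketone): the ammonium salt and formaldehyde give an iminium ion that the ketone enol traps as Mannich base 16, which loses the amine on heating to give the aryl vinyl ketone.

Step 9
Reactants: 13 4-[(2R,3S)-5,7-bis(benzyloxy)-3-[2-(benzyloxy)-5-bromophenyl]-4-oxochroman-2-yl]phenyl pivalate; 17 1-[2,4-bis(benzyloxy)phenyl]prop-2-en-1-one
Product: 18 4-[(2R,3S)-5,7-bis(benzyloxy)-3-{2-(benzyloxy)-5-[(1E)-3-[2,4-bis(benzyloxy)phenyl]-3-oxoprop-1-en-1-yl]phenyl}-4-oxochroman-2-yl]phenyl pivalate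
Conditions: Pd(OAc)2 (5 mol %), P(o-tol)3, n-Bu4NCl, NaHCO3, DMF, 80 °C
Reagents that add atoms: none
Why: Heck reaction: oxidative addition of the ring D C–Br bond to zerovalent palladium, syn insertion of the electron-poor terminal alkene at its CH2 carbon and syn β-hydride elimination give the (E)-enone; the weak, insoluble base and the bulky, poorly nucleophilic phosphine are chosen so that neither the flavanone nor the vinyl ketone meets a soluble base or nucleophile.

Step 10
Reactants: 18 4-[(2R,3S)-5,7-bis(benzyloxy)-3-{2-(benzyloxy)-5-[(1E)-3-[2,4-bis(benzyloxy)phenyl]-3-oxoprop-1-en-1-yl]phenyl}-4-oxochroman-2-yl]phenyl pivalate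
Product: 19 (2R,3S)-5,7-bis(benzyloxy)-3-{2-(benzyloxy)-5-[(1E)-3-[2,4-bis(benzyloxy)phenyl]-3-oxoprop-1-en-1-yl]phenyl}-2-(4-hydroxyphenyl)chroman-4-one
Conditions: Me3SnOH, ClCH2CH2Cl, 70 °C
Reagents that add atoms: none
Why: Ester cleavage by tin-assisted hydroxide transfer (acyl substitution) under essentially neutral conditions; the aryl ester is activated by its phenoxide leaving group, while C3–H, the C2–O1 bond and the enone are not exposed to alkoxide.

Step 11
Reactants: 19 (2R,3S)-5,7-bis(benzyloxy)-3-{2-(benzyloxy)-5-[(1E)-3-[2,4-bis(benzyloxy)phenyl]-3-oxoprop-1-en-1-yl]phenyl}-2-(4-hydroxyphenyl)chroman-4-one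
Product: 20 (2R,3S)-3-{5-[(1E)-3-(2,4-dihydroxyphenyl)-3-oxoprop-1-en-1-yl]-2-hydroxyphenyl}-5,7-dihydroxy-2-(4-hydroxyphenyl)chroman-4-one
Conditions: BCl3, C6HMe5, CH2Cl2, −78 → −40 °C; MeOH quench, cold work-up
Reagents that add atoms: none
Why: Lewis acid ether cleavage: BCl3 coordinates each benzyloxy oxygen and releases benzyl cation equivalents that pentamethylbenzene traps by Friedel–Crafts alkylation, so ring A and the enone are not benzylated; the ring oxygen O1 is a vinylogous ester oxygen and a poorer donor, no reducing agent touches the enone, and the stereocentres are not involved.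

## Compound list

1 | (2-hydroxyphenyl)acetic acid | OC(=O)Cc1ccccc1O | starting material
2 | (5-bromo-2-hydroxyphenyl)acetic acid | OC(=O)Cc1cc(Br)ccc1O | intermediate
3 | benzyl [2-(benzyloxy)-5-bromophenyl]acetate | O=C(Cc1cc(Br)ccc1OCc1ccccc1)OCc1ccccc1 | intermediate
4 | [2-(benzyloxy)-5-bromophenyl]acetic acid | OC(=O)Cc1cc(Br)ccc1OCc1ccccc1 | intermediate
5 | [2-(benzyloxy)-5-bromophenyl]acetyl chloride | ClC(=O)Cc1cc(Br)ccc1OCc1ccccc1 | intermediate
6 | 4-hydroxybenzaldehyde | O=Cc1ccc(O)cc1 | starting material
7 | 4-formylphenyl pivalate | O=Cc1ccc(OC(=O)C(C)(C)C)cc1 | intermediate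
8 | [2-(benzyloxy)-5-bromophenyl]ketene | O=C=Cc1cc(Br)ccc1OCc1ccccc1 | intermediate
9 | 4-[(2S,3S)-3-[2-(benzyloxy)-5-bromophenyl]-4-oxooxetan-2-yl]phenyl pivalate (cis) | Brc1ccc(OCc2ccccc2)c([C@@H]2C(=O)O[C@@H]2c2ccc(OC(=O)C(C)(C)C)cc2)c1 | intermediate
10 | 3,5-bis(benzyloxy)phenol | Oc1cc(OCc2ccccc2)cc(OCc2ccccc2)c1 | starting material
11 | potassium (2S,3R)-3-[3,5-bis(benzyloxy)phenoxy]-2-[2-(benzyloxy)-5-bromophenyl]-3-[4-(pivaloyloxy)phenyl]propanoate | [K+].[O-]C(=O)[C@@H](c1cc(Br)ccc1OCc1ccccc1)[C@@H](Oc1cc(OCc2ccccc2)cc(OCc2ccccc2)c1)c1ccc(OC(=O)C(C)(C)C)cc1 | intermediate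
12 | (2S,3R)-3-[3,5-bis(benzyloxy)phenoxy]-2-[2-(benzyloxy)-5-bromophenyl]-3-[4-(pivaloyloxy)phenyl]propanoic trifluoroacetic anhydride | FC(F)(F)C(=O)OC(=O)[C@@H](c1cc(Br)ccc1OCc1ccccc1)[C@@H](Oc1cc(OCc2ccccc2)cc(OCc2ccccc2)c1)c1ccc(OC(=O)C(C)(C)C)cc1 | intermediate
13 | 4-[(2R,3S)-5,7-bis(benzyloxy)-3-[2-(benzyloxy)-5-bromophenyl]-4-oxochroman-2-yl]phenyl pivalate | Brc1ccc(OCc2ccccc2)c([C@@H]2C(=O)c3c(OCc4ccccc4)cc(OCc4ccccc4)cc3O[C@H]2c2ccc(OC(=O)C(C)(C)C)cc2)c1 | intermediate
14 | 1-(2,4-dihydroxyphenyl)ethanone | CC(=O)c1ccc(O)cc1O | starting material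
15 | 1-[2,4-bis(benzyloxy)phenyl]ethanone | CC(=O)c1ccc(OCc2ccccc2)cc1OCc1ccccc1 | intermediate
16 | 1-[2,4-bis(benzyloxy)phenyl]-3-(diisopropylamino)propan-1-one | CC(C)N(CCC(=O)c1ccc(OCc2ccccc2)cc1OCc1ccccc1)C(C)C | intermediate
17 | 1-[2,4-bis(benzyloxy)phenyl]prop-2-en-1-one | C=CC(=O)c1ccc(OCc2ccccc2)cc1OCc1ccccc1 | intermediate
18 | 4-[(2R,3S)-5,7-bis(benzyloxy)-3-{2-(benzyloxy)-5-[(1E)-3-[2,4-bis(benzyloxy)phenyl]-3-oxoprop-1-en-1-yl]phenyl}-4-oxochroman-2-yl]phenyl pivalate | O=C(/C=C/c1ccc(OCc2ccccc2)c([C@@H]2C(=O)c3c(OCc4ccccc4)cc(OCc4ccccc4)cc3O[C@H]2c2ccc(OC(=O)C(C)(C)C)cc2)c1)c1ccc(OCc2ccccc2)cc1OCc1ccccc1 | intermediate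
19 | (2R,3S)-5,7-bis(benzyloxy)-3-{2-(benzyloxy)-5-[(1E)-3-[2,4-bis(benzyloxy)phenyl]-3-oxoprop-1-en-1-yl]phenyl}-2-(4-hydroxyphenyl)chroman-4-one | O=C(/C=C/c1ccc(OCc2ccccc2)c([C@@H]2C(=O)c3c(OCc4ccccc4)cc(OCc4ccccc4)cc3O[C@H]2c2ccc(O)cc2)c1)c1ccc(OCc2ccccc2)cc1OCc1ccccc1 | intermediate
20 | (2R,3S)-3-{5-[(1E)-3-(2,4-dihydroxyphenyl)-3-oxoprop-1-en-1-yl]-2-hydroxyphenyl}-5,7-dihydroxy-2-(4-hydroxyphenyl)chroman-4-one (CNP0272156.1) | O=C(/C=C/c1ccc(O)c([C@@H]2C(=O)c3c(O)cc(O)cc3O[C@H]2c2ccc(O)cc2)c1)c1ccc(O)cc1O | target

## Step count and risk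

Total step count: 11. Longest linear sequence: 8 steps (steps 1, 2, 3, 5, 6, 9, 10, 11).

**Step 6 (key step).**
- **What may go wrong.** The phenoxide may attack the lactone carbonyl, after which the open-chain aryl ester fragments by retro-aldol or dehydrates. The ambident, phloroglucinol-type phenoxide may alkylate through a ring carbon. C4 may partly ionise, which would blur the inversion. Ring A may be trifluoroacetylated in competition with ring closure.
- **Fallback.** It sets out from lactone 9 and returns at 13.
  - Acyl–oxygen opening with allyl alcohol (i-Pr2NEt, DMAP cat., CH2Cl2, 0 °C) should give allyl (2S,3S)-2-[2-(benzyloxy)-5-bromophenyl]-3-hydroxy-3-[4-(pivaloyloxy)phenyl]propanoate F1 with the carbinol carbon untouched.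
  - A Mitsunobu reaction of F1 with neutral phenol 10 (PPh3, DIAD, toluene, 0 °C) forms O1–C2 with the same inversion, giving allyl (2S,3R)-3-[3,5-bis(benzyloxy)phenoxy]-2-[2-(benzyloxy)-5-bromophenyl]-3-[4-(pivaloyloxy)phenyl]propanoate F2. No free phenoxide is present; dehydration to the cinnamate is what has to be watched.
  - Deallylation (Pd(PPh3)4, morpholine, THF, rt, where the aryl bromide should not undergo oxidative addition) gives (2S,3R)-3-[3,5-bis(benzyloxy)phenoxy]-2-[2-(benzyloxy)-5-bromophenyl]-3-[4-(pivaloyloxy)phenyl]propanoic acid F3.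
  - Trifluoroacetic anhydride in CH2Cl2 at 0 °C then closes ring C through 12 to 13.

**Step 5.**
- **What may go wrong.** Dimerisation of aryl ketene 8 may outrun its capture by the moderately electrophilic aromatic aldehyde. An uncatalysed background pathway may erode cis selectivity or enantioselectivity. The 4-aryl lactone may lose CO2 on warming.
- **Fallback.** It sets out from acid 4 and returns at 9.
  - Mixed-anhydride acylation (PivCl, Et3N, then (S)-4-benzyloxazolidin-2-one, LiCl, THF) gives (S)-4-benzyl-3-{[2-(benzyloxy)-5-bromophenyl]acetyl}oxazolidin-2-one F4.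
  - An Evans aldol reaction with aldehyde 7 (n-Bu2BOTf, i-Pr2NEt, CH2Cl2, −78 → 0 °C) should give the syn adduct (S)-4-benzyl-3-[(2S,3S)-2-[2-(benzyloxy)-5-bromophenyl]-3-hydroxy-3-[4-(pivaloyloxy)phenyl]propanoyl]oxazolidin-2-one F5.
  - Brief treatment with LiOH/H2O2 (THF/H2O, 0 °C) removes the auxiliary to give (2S,3S)-2-[2-(benzyloxy)-5-bromophenyl]-3-hydroxy-3-[4-(pivaloyloxy)phenyl]propanoic acid F6.
  - Carboxyl activation (PhSO2Cl, pyridine, 0 °C) lactonises with retention at both centres, so the syn acid gives cis lactone 9.

**Step 9.**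
- **What may go wrong.** Base-induced enolisation at C3 with β-elimination of O1 would open ring C to an achiral α-aryl chalcone; re-closure would erode the configuration at C2. Vinyl ketone 17 may polymerise. Oxidative addition of the electron-rich bromide may be sluggish.
- **Fallback.** It sets out from bromide 13 and returns at 18, with no base at all.
  - Stille vinylation (tributyl(vinyl)stannane, Pd(PPh3)4, toluene, 90 °C) gives 4-[(2R,3S)-5,7-bis(benzyloxy)-3-[2-(benzyloxy)-5-ethenylphenyl]-4-oxochroman-2-yl]phenyl pivalate F7.
  - Olefin cross-metathesis of F7 with enone 17 (second-generation Hoveyda–Grubbs catalyst, CH2Cl2, 40 °C) should give the (E)-enone 18.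

**Step 10.**
- **What may go wrong.** The hindered aryl pivalate may be cleaved incompletely. Forcing the reaction would start enolisation at C3 with opening of ring C, or addition to the enone.
- **Fallback.** It sets out from 18 and returns at 20, with the order of the last two operations reversed.
  - BCl3 and pentamethylbenzene (CH2Cl2, −78 → −40 °C) first give 4-[(2R,3S)-3-{5-[(1E)-3-(2,4-dihydroxyphenyl)-3-oxoprop-1-en-1-yl]-2-hydroxyphenyl}-5,7-dihydroxy-4-oxochroman-2-yl]phenyl pivalate F8.
  - The pivalate is then hydrolysed enzymatically (pig liver esterase, phosphate buffer pH 7 with DMSO, 30 °C) to 20; aryl pivalates are esterase substrates, and no base is needed.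

## Further compounds

F1 | step 6 | allyl (2S,3S)-2-[2-(benzyloxy)-5-bromophenyl]-3-hydroxy-3-[4-(pivaloyloxy)phenyl]propanoate | C=CCOC(=O)[C@@H](c1cc(Br)ccc1OCc1ccccc1)[C@H](O)c1ccc(OC(=O)C(C)(C)C)cc1
F2 | step 6 | allyl (2S,3R)-3-[3,5-bis(benzyloxy)phenoxy]-2-[2-(benzyloxy)-5-bromophenyl]-3-[4-(pivaloyloxy)phenyl]propanoate | C=CCOC(=O)[C@@H](c1cc(Br)ccc1OCc1ccccc1)[C@@H](Oc1cc(OCc2ccccc2)cc(OCc2ccccc2)c1)c1ccc(OC(=O)C(C)(C)C)cc1
F3 | step 6 | (2S,3R)-3-[3,5-bis(benzyloxy)phenoxy]-2-[2-(benzyloxy)-5-bromophenyl]-3-[4-(pivaloyloxy)phenyl]propanoic acid | OC(=O)[C@@H](c1cc(Br)ccc1OCc1ccccc1)[C@@H](Oc1cc(OCc2ccccc2)cc(OCc2ccccc2)c1)c1ccc(OC(=O)C(C)(C)C)cc1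
F4 | step 5 | (S)-4-benzyl-3-{[2-(benzyloxy)-5-bromophenyl]acetyl}oxazolidin-2-one | O=C(Cc1cc(Br)ccc1OCc1ccccc1)N1C(=O)OC[C@@H]1Cc1ccccc1
F5 | step 5 | (S)-4-benzyl-3-[(2S,3S)-2-[2-(benzyloxy)-5-bromophenyl]-3-hydroxy-3-[4-(pivaloyloxy)phenyl]propanoyl]oxazolidin-2-one | O=C([C@@H](c1cc(Br)ccc1OCc1ccccc1)[C@H](O)c1ccc(OC(=O)C(C)(C)C)cc1)N1C(=O)OC[C@@H]1Cc1ccccc1
F6 | step 5 | (2S,3S)-2-[2-(benzyloxy)-5-bromophenyl]-3-hydroxy-3-[4-(pivaloyloxy)phenyl]propanoic acid | OC(=O)[C@@H](c1cc(Br)ccc1OCc1ccccc1)[C@H](O)c1ccc(OC(=O)C(C)(C)C)cc1
F7 | step 9 | 4-[(2R,3S)-5,7-bis(benzyloxy)-3-[2-(benzyloxy)-5-ethenylphenyl]-4-oxochroman-2-yl]phenyl pivalate | C=Cc1ccc(OCc2ccccc2)c([C@@H]2C(=O)c3c(OCc4ccccc4)cc(OCc4ccccc4)cc3O[C@H]2c2ccc(OC(=O)C(C)(C)C)cc2)c1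
F8 | step 10 | 4-[(2R,3S)-3-{5-[(1E)-3-(2,4-dihydroxyphenyl)-3-oxoprop-1-en-1-yl]-2-hydroxyphenyl}-5,7-dihydroxy-4-oxochroman-2-yl]phenyl pivalate | O=C(/C=C/c1ccc(O)c([C@@H]2C(=O)c3c(O)cc(O)cc3O[C@H]2c2ccc(OC(=O)C(C)(C)C)cc2)c1)c1ccc(O)cc1O
A1 | alternative 1 | 1-[2-[(4-hydroxybenzyl)oxy]-4,6-bis(methoxymethoxy)phenyl]-2-[5-(1,3-dioxolan-2-yl)-2-(methoxymethoxy)phenyl]ethan-1-one | COCOc1ccc(C2OCCO2)cc1CC(=O)c1c(OCOC)cc(OCOC)cc1OCc1ccc(O)cc1
A2 | alternative 1 | (2R,3S)-3-[5-(1,3-dioxolan-2-yl)-2-(methoxymethoxy)phenyl]-2-(4-hydroxyphenyl)-5,7-bis(methoxymethoxy)chroman-4-one | COCOc1ccc(C2OCCO2)cc1[C@@H]1C(=O)c2c(OCOC)cc(OCOC)cc2O[C@H]1c1ccc(O)cc1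
A3 | alternative 2 | 4,6-bis(benzyloxy)-2-hydroxybenzaldehyde | O=Cc1c(O)cc(OCc2ccccc2)cc1OCc1ccccc1
A4 | alternative 2 | 4-[(E)-2-[2-(benzyloxy)-5-bromophenyl]ethenyl]phenol | Oc1ccc(/C=C/c2cc(Br)ccc2OCc2ccccc2)cc1
A5 | alternative 2 | 2,3-trans-5,7-bis(benzyloxy)-3-[2-(benzyloxy)-5-bromophenyl]-2-(4-hydroxyphenyl)-4-methoxychroman (C2 and C3 arranged as in 20) | Brc1ccc(OCc2ccccc2)c([C@@H]2[C@@H](OC)c3c(OCc4ccccc4)cc(OCc4ccccc4)cc3O[C@H]2c2ccc(O)cc2)c1
A6 | alternative 3 | 2-{2-acetoxy-2-[5-bromo-2-(tert-butyldimethylsilyloxy)phenyl]-1-[4-(methoxymethoxy)phenyl]ethoxy}-4,6-bis(methoxymethoxy)benzaldehyde (aryloxy carbon arranged as C2 of 20, acetate carbon either) | O=Cc1c(OCOC)cc(OCOC)cc1O[C@@H](c1ccc(OCOC)cc1)C(OC(C)=O)c1cc(Br)ccc1O[Si](C)(C)C(C)(C)C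
A7 | alternative 3 | (2R,3S)-3-(5-bromo-2-hydroxyphenyl)-5,7-bis(methoxymethoxy)-2-[4-(methoxymethoxy)phenyl]chroman-4-one | Oc1ccc(Br)cc1[C@@H]1C(=O)c2c(OCOC)cc(OCOC)cc2O[C@H]1c1ccc(OCOC)cc1
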